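**Strategy**

The decalin is traced back to an acyclic tetraene in which a (2Z,6E)-farnesoate (C1, C5–C17, C20) is joined to a chiral 2-methylacetoacetate (C2–C4, C18, C19). The key step exploits the head-to-tail spacing C4/C5=C10/C9=C8 and the C8=C17 exocyclic methylene of ring B: Mn(OAc)3 generates the C4 radical, which closes ring A; the C10 radical then closes ring B through the C10–C9 bond, and Cu(OAc)2 turns the C8 radical into the C8=C17 olefin. One operation sets C4, C5, C9 and C10 under control of a (−)-8-phenylmenthyl ester, with C19 axial. Deletion of the C3 ketone, reduction at C19 and acetylation complete the route.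

Key step: step 7

Remark on the chemistry: labdane numbering (C1–C20) is used throughout. The sense of induction by the (1R,2S,5R)-8-phenylmenthyl ester is assumed from the face-shielding model for non-chelated α-methyl β-keto ester radicals; should the opposite sense be found, the enantiomeric alcohol would be used. Compounds 11 and 13 are used as epimer mixtures at the α-carbon, which later becomes the planar C4 radical.

**Route**

Step 1
Reactants: 1 (E)-geranylacetone
Product: 4 methyl (6E)-7,11-dimethyldodeca-6,10-dien-2-ynoate, via enol phosphate 2 (not isolated), via lithium acetylide 3 (not isolated)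
Conditions: LiN(iPr)2 (1.1 equiv), THF, −78 °C; ClP(O)(OEt)2, −78 °C to rt; LiN(iPr)2 (2.3 equiv), −78 °C to rt; ClCO2Me (3 equiv), −78 to 0 °C
Reagents that add atoms: methyl chloroformate COC(=O)Cl (diethyl chlorophosphate CCOP(=O)(Cl)OCC adds atoms only to intermediate 2)
Why: Kinetic enolisation of the methyl ketone at CH3, O-phosphorylation, amide-induced β-elimination of the enol phosphate to the terminal alkyne (held as its acetylide) and C-acylation by the chloroformate convert the methyl ketone into the ynoate without touching the 5E olefin (methyl ketone to alkyne conversion via an enol phosphate, then acetylide carboxymethylation).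

Step 2
Reactants: 4 methyl (6E)-7,11-dimethyldodeca-6,10-dien-2-ynoate
Product: 6 methyl (2Z,6E)-3,7,11-trimethyldodeca-2,6,10-trienoate, via alkenylcuprate 5 (not isolated)
Conditions: Me2CuLi (from CuI and 2 MeLi, 1.5 equiv), THF, −78 °C; MeOH quench at −78 °C
Reagents that add atoms: lithium dimethylcuprate [Li+].C[Cu-]C (one methyl group)
Why: Conjugate addition of the cuprate to the ynoate is a syn-carbocupration, and at −78 °C the alkenylcuprate keeps its geometry and is protonated with retention, so the new methyl group and H14 end up cis and the chain cis to CO2CH3, which fixes the 13Z olefin.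

Step 3
Reactants: 6 methyl (2Z,6E)-3,7,11-trimethyldodeca-2,6,10-trienoate
Product: 7 methyl (2Z,6E,10E)-12-hydroxy-3,7,11-trimethyldodeca-2,6,10-trienoate
Conditions: SeO2 (0.2 equiv), t-BuOOH (3 equiv), salicylic acid (0.1 equiv), CH2Cl2, 0 °C to rt
Reagents that add atoms: tert-butyl hydroperoxide CC(C)(C)OO (terminal oxidant that supplies the oxygen atom through catalytic SeO2)
Why: Riley-type allylic oxidation (ene reaction, then [2,3]-sigmatropic shift) should select the E-methyl group of the terminal, most electron-rich trisubstituted olefin, the enoate olefin being deactivated and the internal olefin more hindered, and the mechanism delivers the E-allylic alcohol.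

Step 4
Reactants: 7 methyl (2Z,6E,10E)-12-hydroxy-3,7,11-trimethyldodeca-2,6,10-trienoate
Product: 8 methyl (2Z,6E,10E)-12-bromo-3,7,11-trimethyldodeca-2,6,10-trienoate
Conditions: CBr4, PPh3, CH2Cl2, 0 °C
Reagents that add atoms: carbon tetrabromide BrC(Br)(Br)Br
Why: The Appel reaction replaces the primary allylic hydroxyl by bromide through SN2 attack on the alkoxyphosphonium ion under neutral conditions that leave the Z-enoate and both E olefins unchanged.

Step 5
Reactants: 9 (−)-8-phenylmenthol; 10 ethyl 2-methyl-3-oxobutanoate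
Product: 11 (1R,2S,5R)-8-phenylmenthyl 2-methyl-3-oxobutanoate
Conditions: DMAP (0.3 equiv), toluene, reflux, 4 Å molecular sieves to remove EtOH
Reagents that add atoms: none
Why: DMAP-catalysed transesterification of a β-keto ester (through the acylketene) should acylate even this hindered secondary alcohol once ethanol is removed, and the α-centre, formed as a mixture, is erased later.

Step 6
Reactants: 11 (1R,2S,5R)-8-phenylmenthyl 2-methyl-3-oxobutanoate; 8 methyl (2Z,6E,10E)-12-bromo-3,7,11-trimethyldodeca-2,6,10-trienoate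
Product: 13 1-methyl 16-[(1R,2S,5R)-8-phenylmenthyl] (2Z,6E,10E)-3,7,11,15-tetramethyl-14-oxohexadeca-2,6,10-trienedioate, via sodium lithium dianion 12 (not isolated)
Conditions: NaH, THF, 0 °C; n-BuLi, 0 °C; then 8, −78 to −20 °C; AcOH quench
Reagents that add atoms: none
Why: γ-Alkylation of a β-keto ester dianion: the terminal carbanion is the most nucleophilic site and should displace the allylic bromide (SN2, forming C1–C2) at −78 °C faster than it attacks the conjugated methyl ester or deprotonates the enoate.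

Step 7
Reactants: 13 1-methyl 16-[(1R,2S,5R)-8-phenylmenthyl] (2Z,6E,10E)-3,7,11,15-tetramethyl-14-oxohexadeca-2,6,10-trienedioate
Product: 14 15-methyl 19-[(1R,2S,5R)-8-phenylmenthyl] (13Z)-3-oxolabda-8(17),13-diene-15,19-dioate
Conditions: Mn(OAc)3·2H2O (2.2 equiv), Cu(OAc)2·H2O (1.5 equiv), degassed AcOH, 25 °C
Reagents that add atoms: none
Why: Mn(OAc)3 enolises and oxidises the α-methyl β-keto ester to the electrophilic tertiary C4 radical, which adds to C5, the resulting C10 radical adds to C9, and Cu(OAc)2 traps the C8 radical as an alkylcopper species of trivalent copper that undergoes β-hydride elimination into the C17 methyl group to give the C8=C17 olefin, Mn(OAc)3 returning the monovalent copper to Cu(OAc)2. The closest known reaction type is the Mn(OAc)3/Cu(OAc)2 oxidative free-radical polyene cyclisation of unsaturated α-methyl β-keto esters carrying an 8-phenylmenthyl ester auxiliary. Ring A closes 6-endo-trig (C4–C5) and ring B closes 6-endo-trig (C10–C9), both through chair transition states. The E geometry of the C5=C10 and C8=C9 olefins in the chair–chair array sets the trans ring fusion (5α-H, 10β-CH3) and the equatorial C9 side chain (9α-H), the radical reacts with its ester carbonyl anti to the C3 ketone so that the C19 ester becomes axial (4β, cis to C20), and the phenyl ring of the auxiliary covers one face of the planar radical so that C5 bonds on the open face, which fixes the absolute configuration. The step needs 6-endo over 5-exo closure (secured by the methyl groups on C10 and C8, which make the endo radicals tertiary), oxidation of the C8 radical ahead of its 5-exo addition to C13 of the enoate (secured by near-saturating Cu(OAc)2 and by the β,β-disubstitution and congestion at C13) and exocyclic over endocyclic olefin formation (secured by the preference of the copper intermediate for the unhindered methyl hydrogens). The minor auxiliary-derived diastereomer and any endocyclic olefin isomers are diastereomers or regioisomers of 14 and are to be removed by chromatography.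

Step 8
Reactants: 14 15-methyl 19-[(1R,2S,5R)-8-phenylmenthyl] (13Z)-3-oxolabda-8(17),13-diene-15,19-dioate
Product: 15 15-methyl 19-[(1R,2S,5R)-8-phenylmenthyl] (13Z)-3-(tosylhydrazono)labda-8(17),13-diene-15,19-dioate
Conditions: TsNHNH2 (2 equiv), PPTS (cat.), EtOH, 70 °C
Reagents that add atoms: 4-methylbenzenesulfonohydrazide Cc1ccc(cc1)S(=O)(=O)NN
Why: Condensation of the only ketone (C3) with tosylhydrazide gives the hydrazone, while both esters, the enoate and the C8=C17 olefin are inert to these nearly neutral conditions.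

Step 9
Reactants: 15 15-methyl 19-[(1R,2S,5R)-8-phenylmenthyl] (13Z)-3-(tosylhydrazono)labda-8(17),13-diene-15,19-dioate
Product: 17 15-methyl 19-[(1R,2S,5R)-8-phenylmenthyl] (13Z)-labda-8(17),13-diene-15,19-dioate, via N-boryl tosylhydrazide 16 (not isolated)
Conditions: catecholborane (2 equiv), CHCl3, 0 °C to rt; then NaOAc·3H2O, reflux
Reagents that add atoms: none
Why: Caglioti-type reductive deoxygenation: catecholborane delivers hydride to C=N, acetate triggers loss of sulfinate and the diazene loses N2 to leave CH2 at C3, with neither a carbocation nor a strong base to move the C8=C17 olefin or touch the enoate.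

Step 10
Reactants: 17 15-methyl 19-[(1R,2S,5R)-8-phenylmenthyl] (13Z)-labda-8(17),13-diene-15,19-dioate
Product: 18 (13Z)-19-[(1R,2S,5R)-8-phenylmenthyloxy]-19-oxolabda-8(17),13-dien-15-oic acid
Conditions: LiOH·H2O, THF/MeOH/H2O, rt to 40 °C; then cold 1 M HCl to pH 3
Reagents that add atoms: lithium hydroxide [Li+].[OH-] (the oxygen of the new carboxyl OH)
Why: Saponification (acyl–oxygen cleavage) should take only the unhindered methyl enoate, because the axial, neopentyl-type C19 ester of a bulky secondary alcohol is shielded, and the Z geometry of a β,β-disubstituted enoate is retained.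

Step 11
Reactants: 18 (13Z)-19-[(1R,2S,5R)-8-phenylmenthyloxy]-19-oxolabda-8(17),13-dien-15-oic acid
Product: 19 (13Z)-19-hydroxylabda-8(17),13-dien-15-oic acid
Conditions: LiEt3BH (6 equiv), THF, 0 to 50 °C; then H2O and cold 1 M HCl
Reagents that add atoms: none
Why: LiEt3BH first deprotonates the acid to a lithium carboxylate that it does not reduce, while it reduces the C19 ester by two hydride transfers to the primary alcohol and releases the auxiliary alcohol 9 for recovery (chemoselective ester reduction in the presence of a carboxylate).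

Step 12
Reactants: 19 (13Z)-19-hydroxylabda-8(17),13-dien-15-oic acid
Product: 21 (13Z)-19-acetoxylabda-8(17),13-dien-15-oic acid, via mixed anhydride 20 (not isolated)
Conditions: Ac2O (3 equiv), pyridine, rt; then H2O/THF, NaHCO3, rt; acidify to pH 3
Reagents that add atoms: acetic anhydride CC(=O)OC(C)=O
Why: O-Acetylation of the primary C19 alcohol, with the mixed anhydride formed at C15 hydrolysed back to the free acid on aqueous work-up, gives the target without a strong base that could isomerise the Z-enoic acid.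

**Compound list**

1 | (E)-geranylacetone, (5E)-6,10-dimethylundeca-5,9-dien-2-one | CC(=O)CC/C=C(\C)CCC=C(C)C | starting material
2 | diethyl (5E)-6,10-dimethylundeca-1,5,9-trien-2-yl phosphate (enol phosphate) | C=C(OP(=O)(OCC)OCC)CC/C=C(\C)CCC=C(C)C | intermediate (not isolated)
3 | [(5E)-6,10-dimethylundeca-5,9-dien-1-yn-1-yl]lithium (lithium acetylide) | [Li]C#CCC/C=C(\C)CCC=C(C)C | intermediate (not isolated)
4 | methyl (6E)-7,11-dimethyldodeca-6,10-dien-2-ynoate | COC(=O)C#CCC/C=C(\C)CCC=C(C)C | intermediate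
5 | lithium methyl(alkenyl)cuprate from syn-addition to 4 (Cu on C2, cis to the new C3 methyl; chain cis to CO2CH3) | [Li+].COC(=O)/C([Cu-]C)=C(C)\CC/C=C(\C)CCC=C(C)C | intermediate (not isolated)
6 | methyl (2Z,6E)-3,7,11-trimethyldodeca-2,6,10-trienoate, methyl (2Z,6E)-farnesoate | COC(=O)/C=C(C)\CC/C=C(\C)CCC=C(C)C | intermediate
7 | methyl (2Z,6E,10E)-12-hydroxy-3,7,11-trimethyldodeca-2,6,10-trienoate | COC(=O)/C=C(C)\CC/C=C(\C)CC/C=C(\C)CO | intermediate
8 | methyl (2Z,6E,10E)-12-bromo-3,7,11-trimethyldodeca-2,6,10-trienoate | COC(=O)/C=C(C)\CC/C=C(\C)CC/C=C(\C)CBr | intermediate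
9 | (−)-8-phenylmenthol, (1R,2S,5R)-5-methyl-2-(2-phenylpropan-2-yl)cyclohexan-1-ol | O[C@@H]1C[C@H](C)CC[C@H]1C(C)(C)c1ccccc1 | starting material
10 | ethyl 2-methyl-3-oxobutanoate (racemic) | CCOC(=O)C(C)C(C)=O | starting material
11 | (1R,2S,5R)-5-methyl-2-(2-phenylpropan-2-yl)cyclohexyl 2-methyl-3-oxobutanoate (epimers at C2 of the acyl part) | CC(=O)C(C)C(=O)O[C@@H]1C[C@H](C)CC[C@H]1C(C)(C)c1ccccc1 | intermediate
12 | sodium lithium 1,3-dienolate (dianion) of 11 | [Na+].[Li+].C=C([O-])C(C)=C([O-])O[C@@H]1C[C@H](C)CC[C@H]1C(C)(C)c1ccccc1 | intermediate (not isolated)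
13 | 1-methyl 16-[(1R,2S,5R)-8-phenylmenthyl] (2Z,6E,10E)-3,7,11,15-tetramethyl-14-oxohexadeca-2,6,10-trienedioate (epimers at C15) | COC(=O)/C=C(C)\CC/C=C(\C)CC/C=C(\C)CCC(=O)C(C)C(=O)O[C@@H]1C[C@H](C)CC[C@H]1C(C)(C)c1ccccc1 | intermediate
14 | 15-methyl 19-[(1R,2S,5R)-8-phenylmenthyl] (13Z)-3-oxolabda-8(17),13-diene-15,19-dioate (4β axial ester, 4α-CH3, 5α-H, 9α-H, 10β-CH3) | C=C1CC[C@H]2[C@@](C)(C(=O)O[C@@H]3C[C@H](C)CC[C@H]3C(C)(C)c3ccccc3)C(=O)CC[C@]2(C)[C@H]1CC/C(C)=C\C(=O)OC | intermediate
15 | 3-tosylhydrazone of 14 | C=C1CC[C@H]2[C@@](C)(C(=O)O[C@@H]3C[C@H](C)CC[C@H]3C(C)(C)c3ccccc3)C(=NNS(=O)(=O)c3ccc(C)cc3)CC[C@]2(C)[C@H]1CC/C(C)=C\C(=O)OC | intermediate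
16 | 3-[N-(1,3,2-benzodioxaborol-2-yl)-N'-tosylhydrazino] adduct of 15 (C3 configuration undefined) | C=C1CC[C@H]2[C@@](C)(C(=O)O[C@@H]3C[C@H](C)CC[C@H]3C(C)(C)c3ccccc3)C(N(B3Oc4ccccc4O3)NS(=O)(=O)c3ccc(C)cc3)CC[C@]2(C)[C@H]1CC/C(C)=C\C(=O)OC | intermediate (not isolated)
17 | 15-methyl 19-[(1R,2S,5R)-8-phenylmenthyl] (13Z)-labda-8(17),13-diene-15,19-dioate | C=C1CC[C@H]2[C@@](C)(C(=O)O[C@@H]3C[C@H](C)CC[C@H]3C(C)(C)c3ccccc3)CCC[C@]2(C)[C@H]1CC/C(C)=C\C(=O)OC | intermediate
18 | (13Z)-19-[(1R,2S,5R)-8-phenylmenthyloxy]-19-oxolabda-8(17),13-dien-15-oic acid | C=C1CC[C@H]2[C@@](C)(C(=O)O[C@@H]3C[C@H](C)CC[C@H]3C(C)(C)c3ccccc3)CCC[C@]2(C)[C@H]1CC/C(C)=C\C(=O)O | intermediate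
19 | (13Z)-19-hydroxylabda-8(17),13-dien-15-oic acid (4S,5R,9S,10R) | C=C1CC[C@H]2[C@@](C)(CO)CCC[C@]2(C)[C@H]1CC/C(C)=C\C(=O)O | intermediate
20 | acetic (13Z)-19-acetoxylabda-8(17),13-dien-15-oic anhydride | C=C1CC[C@H]2[C@@](C)(COC(C)=O)CCC[C@]2(C)[C@H]1CC/C(C)=C\C(=O)OC(C)=O | intermediate (not isolated)
21 | (13Z)-19-acetoxylabda-8(17),13-dien-15-oic acid, (2Z)-5-[(1S,4aR,5S,8aR)-5-(acetoxymethyl)-5,8a-dimethyl-2-methylidenedecahydronaphthalen-1-yl]-3-methylpent-2-enoic acid | C=C1CC[C@H]2[C@@](C)(COC(C)=O)CCC[C@]2(C)[C@H]1CC/C(C)=C\C(=O)O | target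

**Step count and risks**

Total step count: 12. Longest linear sequence: 11 steps (steps 1–4 and 6–12 from 1; step 5 is a one-step branch).

Steps most likely to fail:

1. Step 7. The C8 radical may add 5-exo to the nearby enoate olefin before Cu(OAc)2 oxidises it, or the auxiliary may discriminate the two faces of the C4 radical too weakly. The fallback builds the enoate only after the cascade and sets out from 1. Ketalisation (ethylene glycol, PPTS, benzene, reflux with removal of water) should give 2-[(3E)-4,8-dimethylnona-3,7-dienyl]-2-methyl-1,3-dioxolane F1. Allylic oxidation as in step 3 should give (2E,6E)-2,6-dimethyl-9-(2-methyl-1,3-dioxolan-2-yl)nona-2,6-dien-1-ol F2, and the Appel reaction the corresponding allylic bromide F3. Alkylation of dianion 12 as in step 6 should give the ketal-bearing keto ester F4. Mn(OAc)3·2H2O and Cu(OAc)2·H2O in EtOH should then give the bicyclic 3-oxo ketal F5, in which no π-acceptor lies within reach of C8. Tosylhydrazide should give the hydrazone F6, and catecholborane, through the N-boryl adduct F7 (not isolated), followed by NaOAc should give the 3-deoxy ketal F8. PPTS in wet acetone should free the methyl ketone F9. The one-pot sequence of step 1, through the enol phosphate F10 and the lithium acetylide F11, should give the ynoate F12. Me2CuLi at −78 °C, through the alkenylcuprate F13, should deliver 17, where the route is rejoined before step 10.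

2. Step 9. Hydride delivery to the hindered C3 hydrazone may be slow, and elimination to a C2=C3 olefin may compete. The fallback replaces hydrazone chemistry by radical deoxygenation and sets out from 14. NaBH4 (MeOH/THF, 0 °C) should reduce only the ketone, from the α face, to the 3β-hydroxy diester F14. PhOC(S)Cl, pyridine and DMAP should give the 3β-O-phenoxythiocarbonyl derivative F15. Bu3SnH and AIBN in toluene at 90 °C (Barton–McCombie deoxygenation) should give 17, where the route is rejoined before step 10.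

3. Step 11. Hydride attack at the shielded axial C19 ester may be incomplete, or the C15 carboxylate may be over-reduced. The fallback uses global reduction and selective re-oxidation and sets out from 17. LiAlH4 in refluxing THF should reduce both esters to (13Z)-labda-8(17),13-diene-15,19-diol F16, with the auxiliary alcohol 9 recovered. MnO2 in CH2Cl2 should oxidise only the allylic alcohol to (13Z)-19-hydroxylabda-8(17),13-dien-15-al F17. Pinnick oxidation (NaClO2, NaH2PO4, 2-methyl-2-butene, t-BuOH/H2O) should give 19, where the route is rejoined before step 12.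

Further compounds
F1 | step 7 | 2-[(3E)-4,8-dimethylnona-3,7-dienyl]-2-methyl-1,3-dioxolane | CC1(CC/C=C(\C)CCC=C(C)C)OCCO1
F2 | step 7 | (2E,6E)-2,6-dimethyl-9-(2-methyl-1,3-dioxolan-2-yl)nona-2,6-dien-1-ol | CC1(CC/C=C(\C)CC/C=C(\C)CO)OCCO1
F3 | step 7 | 2-[(3E,7E)-9-bromo-4,8-dimethylnona-3,7-dienyl]-2-methyl-1,3-dioxolane | CC1(CC/C=C(\C)CC/C=C(\C)CBr)OCCO1
F4 | step 7 | (1R,2S,5R)-8-phenylmenthyl (6E,10E)-2,6,10-trimethyl-13-(2-methyl-1,3-dioxolan-2-yl)-3-oxotrideca-6,10-dienoate (epimers at C2) | CC1(CC/C=C(\C)CC/C=C(\C)CCC(=O)C(C)C(=O)O[C@@H]2C[C@H](C)CC[C@H]2C(C)(C)c2ccccc2)OCCO1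
F5 | step 7 | (1R,2S,5R)-8-phenylmenthyl 13,13-(ethylenedioxy)-3-oxo-14,15-dinorlabd-8(17)-en-19-oate | C=C1CC[C@H]2[C@@](C)(C(=O)O[C@@H]3C[C@H](C)CC[C@H]3C(C)(C)c3ccccc3)C(=O)CC[C@]2(C)[C@H]1CCC1(C)OCCO1
F6 | step 7 | 3-tosylhydrazone of F5 | C=C1CC[C@H]2[C@@](C)(C(=O)O[C@@H]3C[C@H](C)CC[C@H]3C(C)(C)c3ccccc3)C(=NNS(=O)(=O)c3ccc(C)cc3)CC[C@]2(C)[C@H]1CCC1(C)OCCO1
F7 | step 7 | N-(1,3,2-benzodioxaborol-2-yl) tosylhydrazide adduct of F6 (not isolated) | C=C1CC[C@H]2[C@@](C)(C(=O)O[C@@H]3C[C@H](C)CC[C@H]3C(C)(C)c3ccccc3)C(N(B3Oc4ccccc4O3)NS(=O)(=O)c3ccc(C)cc3)CC[C@]2(C)[C@H]1CCC1(C)OCCO1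
F8 | step 7 | (1R,2S,5R)-8-phenylmenthyl 13,13-(ethylenedioxy)-14,15-dinorlabd-8(17)-en-19-oate | C=C1CC[C@H]2[C@@](C)(C(=O)O[C@@H]3C[C@H](C)CC[C@H]3C(C)(C)c3ccccc3)CCC[C@]2(C)[C@H]1CCC1(C)OCCO1
F9 | step 7 | (1R,2S,5R)-8-phenylmenthyl 13-oxo-14,15-dinorlabd-8(17)-en-19-oate | C=C1CC[C@H]2[C@@](C)(C(=O)O[C@@H]3C[C@H](C)CC[C@H]3C(C)(C)c3ccccc3)CCC[C@]2(C)[C@H]1CCC(C)=O
F10 | step 7 | enol phosphate of F9 (diethyl phosphate on C13, terminal C13=CH2; not isolated) | C=C1CC[C@H]2[C@@](C)(C(=O)O[C@@H]3C[C@H](C)CC[C@H]3C(C)(C)c3ccccc3)CCC[C@]2(C)[C@H]1CCC(=C)OP(=O)(OCC)OCC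
F11 | step 7 | lithium acetylide from F10 (C13≡C–Li; not isolated) | C=C1CC[C@H]2[C@@](C)(C(=O)O[C@@H]3C[C@H](C)CC[C@H]3C(C)(C)c3ccccc3)CCC[C@]2(C)[C@H]1CCC#C[Li]
F12 | step 7 | 15-methyl 19-[(1R,2S,5R)-8-phenylmenthyl] 16-norlabd-8(17)-en-13-yne-15,19-dioate | C=C1CC[C@H]2[C@@](C)(C(=O)O[C@@H]3C[C@H](C)CC[C@H]3C(C)(C)c3ccccc3)CCC[C@]2(C)[C@H]1CCC#CC(=O)OC
F13 | step 7 | lithium methyl(alkenyl)cuprate from syn-addition to F12 (Cu on C14, cis to the new C16 methyl; not isolated) | [Li+].C=C1CC[C@H]2[C@@](C)(C(=O)O[C@@H]3C[C@H](C)CC[C@H]3C(C)(C)c3ccccc3)CCC[C@]2(C)[C@H]1CC/C(C)=C(/[Cu-]C)C(=O)OC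
F14 | step 9 | 15-methyl 19-[(1R,2S,5R)-8-phenylmenthyl] (13Z)-3β-hydroxylabda-8(17),13-diene-15,19-dioate | C=C1CC[C@H]2[C@@](C)(C(=O)O[C@@H]3C[C@H](C)CC[C@H]3C(C)(C)c3ccccc3)[C@@H](O)CC[C@]2(C)[C@H]1CC/C(C)=C\C(=O)OC
F15 | step 9 | 15-methyl 19-[(1R,2S,5R)-8-phenylmenthyl] (13Z)-3β-(phenoxythiocarbonyloxy)labda-8(17),13-diene-15,19-dioate | C=C1CC[C@H]2[C@@](C)(C(=O)O[C@@H]3C[C@H](C)CC[C@H]3C(C)(C)c3ccccc3)[C@@H](OC(=S)Oc3ccccc3)CC[C@]2(C)[C@H]1CC/C(C)=C\C(=O)OC
F16 | step 11 | (13Z)-labda-8(17),13-diene-15,19-diol | C=C1CC[C@H]2[C@@](C)(CO)CCC[C@]2(C)[C@H]1CC/C(C)=C\CO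
F17 | step 11 | (13Z)-19-hydroxylabda-8(17),13-dien-15-al | C=C1CC[C@H]2[C@@](C)(CO)CCC[C@]2(C)[C@H]1CC/C(C)=C\C=O
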